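## Structural features

The target (C20H34BrClO2) is a 7-oxabicyclo[2.2.1]heptane: a cyclohexane C1–C6 whose C1 and C4 are bridged by the ether oxygen O7. C1 carries a methyl group, C2 a 3-hydroxy-3-methylpent-4-enyl chain (C1'–C5'), and C3 a methyl group plus a 3-bromo-4-chloro-4-methylpentyl chain (C1''–C4''). Four contiguous stereocentres lie on the bicycle, C1(S)–C2(S)–C3(S)–C4(R). C1 and C3 are quaternary, the C2 chain is endo (anti to O7) and the C3 chain is exo (syn to O7), so the two chains are trans and the C3 methyl is cis to the C2 chain. Two further stereocentres are isolated from the ring: the tertiary vinyl carbinol C3'(S) and the secondary bromide C3''(S), which is flanked by the tertiary chloride C4''. The fragile groups are the tertiary allylic alcohol (ionisation and allylic transposition in acid), the β-bromo tertiary chloride (elimination with base, solvolysis through a bromonium ion, reduction by hydrides and low-valent metals) and the strained bridged ether towards strong Lewis acids. The real difficulty is twofold: the congested C1–C4 array with two quaternary centres, and the two remote centres C3' and C3'' that no ring stereocentre can influence. The key step uses the fact that, once the core and the carbinol exist, the trisubstituted C3''=C4'' alkene is the most electron-rich π bond (the other is the monosubstituted C4'=C5' vinyl group). It is polarised so that bromine goes to C3'' and chloride to tertiary C4'', leaving only the choice of alkene face to a catalyst. Acyclic intermediates are described below with the locants of the target ("future C2" and so on).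

## Logic of the disconnections

**27 to 25.** The C3''–Br and C4''–Cl bonds are cut. They are the most labile bonds of 27, and their anti, Markovnikov relationship is what opening of a bromonium ion (26) by chloride delivers. The gain is a halogen-free compound whose only reactive site of that kind is an isolated trisubstituted alkene, so no earlier step has to tolerate a halide. The demand on the forward step is heavy: it must pick one face of an alkene three bonds from the nearest stereocentre, prefer this alkene to the vinyl group, and let chloride win over water. The free hydroxyl of 25 is kept, since it cannot reach C3'' or C4'' and helps solubility in a partly aqueous medium.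

**25 to 24, 23 and 22.** The C3' carbinol is read as the reductively opened form of a 2,3-epoxy alcohol, so the C4'–O bond of 23 (through the C5'–I bond of 24) is the bond that is "cut". The reason is that an isolated tertiary vinyl carbinol can be set reliably only by reagent control, and allylic alcohol epoxidation gives that. The gain is that the stereocentre becomes a (Z)-trisubstituted allylic alcohol in 22. The demand is that the epoxidation be controlled by the tartrate alone and that the reductive opening never break the C3'–O bond.

**22 to 17 and 20.** The C2'–C3' bond (sp3–sp2) is cut. This makes the side chain convergent and takes the alkene geometry ready-made from 20, instead of from a ketone olefination that would give geometric mixtures. The gain is a four-carbon piece 20 and a core 17 that carries only a vinyl group. The demand is that hydroboration of 17 to 21 touch only the vinyl group and that the coupling retain the geometry of 20.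

**20 to 18.** The C–I bond is cut and the alkene returned to an alkyne. The hydroxyl-directed trans-hydroalumination through 19 fixes both regiochemistry and geometry. The demand is clean iodinolysis with retention.

**17 to 16, 15 and 14.** The C1'=C2' bond is cut to an aldehyde, which goes back through the alcohol to the acetate. This is functional-group adjustment only. The demand is that the C2 stereocentre next to the formyl group of 16 not epimerise.

**14 to 12.** The C2–C3 bond and the O7–C1 bond are cut. One cationic event (through 13) builds both rings and sets C1, C2 and C3 relative to C4. The gain is the largest of the route: a bicycle with four contiguous stereocentres becomes an acyclic triene oxide with one oxirane and two alkene geometries. The demands are a (Z)-alkene at the acetate end, a cis-oxirane of defined absolute configuration, ionisation at the quaternary oxirane carbon, and capture of the cation by oxygen faster than proton loss.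

**12 to 11, 10, 9 and 7.** The C1–CH3 bond and the C2–C1' bond are cut, returning the (Z)-trisubstituted alkene to a terminal alkyne. syn-Carbocupration of an alkynoate is the most dependable way to a (Z)-β-methyl enoate. The gain is loss of one geometric element. The demand is low temperature throughout, so that the vinylcopper intermediate does not isomerise and the oxirane survives organometallic reagents.

**7 to 6, then 3 and 4.** The C5–C6 bond is cut, giving a ten-carbon epoxy electrophile and a three-carbon propargyl nucleophile (5, from 4). The demand is that displacement at the primary triflate be much faster than attack on the trisubstituted oxirane.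

**3 to 2 and 1.** The two oxirane C–O bonds are cut. Compound 1 supplies the (Z)-alkene that becomes the cis-oxirane, and its allylic hydroxyl allows absolute control and serves afterwards as the leaving group. The demand is the correct tartrate enantiomer and no reaction at the distal alkene.

## Other disconnections considered

**Alternative 1:** The cut is the C3–C4 bond of the bicycle, which leads back to a 2,2-disubstituted oxolane. (S)-Linalool A1 would supply the methyl-bearing carbinol carbon (future C1) and, after alkene cleavage, ring closure and oxidation of the vinyl group, the diazoketone A2. In the forward key step Rh2(OAc)4 would convert A2 into a rhodium carbenoid whose carbon (future C3) inserts into the ether α-C–H bond at the future C4 on the face carrying the acyl group, closing the cyclopentanone of ketone A3.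
- In its favour: the absolute configuration of C1 and C4 comes from the chiral pool, the insertion is into an activated C–H bond through a five-membered transition state, and A3 is reached in few steps.
- Against it here: A3 carries none of the difficult substituents. C3 must be made quaternary by two enolate alkylations (methyl first, then the chain from the exo face, which is the right sense). The C2 carbonyl, then flanked by two quaternary carbons, must be turned into an endo carbon chain, and olefination of such a ketone is expected to be sluggish. C3' and C3'' are not addressed.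
- Comparison: on absolute control of the core Alternative 1 is the better plan. On mechanism its key step is a known reaction class and so better founded than step 18, and about equal to step 9. On step economy it is expected to be worse, because step 9 installs both branches together with the rings. On the halogen problem the two are equal, since the same late bromochlorination would still be needed.

**Alternative 2:** The cut is through C2–C3 and O7–C1, which unfolds the bicycle to compound 12. Forward, MeAlCl2 at −78 °C would ionise the oxirane at its quaternary carbon, the (Z)-alkene would attack through the future C2, and the oxygen left on C4 would capture the C1 cation to give the bicyclic acetate A4. A4 is the same compound as 14, so this disconnection is not a rival of the chosen plan but its core-forming step 9.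
- In its favour: two rings, two skeletal bonds and three stereocentres are formed in one known type of reaction, with relative configuration from two alkene geometries and absolute configuration from one epoxidation.
- Against it: proton loss, hydride shift or a boat-type attack can divert the cation, and it does not address C3' or C3''.
- Comparison: as a generator of complexity, and in precedent, it is the better of the two steps. As the step that defines the whole strategy it is the weaker, because a β-bromo tertiary chloride could not be carried through MeAlCl2, cuprate, hydride, borane and zinc chemistry. A plan centred on it would therefore still end with an uncontrolled or enzymatic addition of BrCl. In step economy the two are equal, being the same route as far as 25.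

**Alternative 3:** The cuts are the C2–C1' and C3–C1'' bonds, made on a monocyclic enone in which the O7–C4 bond is still open. In enone A5 the silyloxy carbon is the future C1 and the carbonyl carbon the future C4. Forward, Grignard reagent A6 with CuBr·SMe2 and Me3SiCl would add to C2 anti to the silyloxy group. The silyl enol ether would be converted with MeLi into the lithium enolate and allylated at C3 trans to the new chain, giving cyclohexanone A7.
- In its favour: vicinal trans dialkylation of a cyclohexenone is dependable, C2 and C3 are set by substrate control from the single stereocentre of A5, and the two chains arrive with different handles.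
- Against it: allylation of a tetrasubstituted enolate beside a branched carbon may be slow or leak to oxygen. The oxygen bridge must still be closed by reduction of the C4 ketone to the alcohol trans to the C1 oxygen, activation and displacement through a boat, with elimination as a competitor. The allyl group needs a one-carbon extension and capping, the ketal must become the vinyl carbinol with separate control of C3', and enantiopure A5 itself costs several steps.
- Comparison: on the C2/C3 relative configuration the alternative is arguably the better, since it relies on two sterically controlled additions and not on a chair preference in a cationic cyclisation. Its key step is as reliable as step 9 and better founded than step 18. It is worse in step economy and equal on the halogen problem.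

Key step: step 18

Remark on the chemistry: C3'' is separated from the nearest ring stereocentre C3 by three C–C bonds (C3''–C2''–C1''–C3), and it is assumed that a recombinant algal vanadium-dependent bromoperoxidase that accepts lipophilic terpenoids is available.

## Route

Step 1
Reactants: 1 nerol, (2Z)-3,7-dimethylocta-2,6-dien-1-ol
Product: 2 [(2R,3S)-3-methyl-3-(4-methylpent-3-en-1-yl)oxiran-2-yl]methanol (cis-oxirane)
Conditions: Ti(OiPr)4 (cat.), D-(−)-diethyl tartrate, t-BuOOH, 4 Å molecular sieves, CH2Cl2, −20 °C
Reagents that add atoms: tert-butyl hydroperoxide, CC(C)(C)OO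
Why: Sharpless asymmetric epoxidation; the titanium tartrate binds the allylic hydroxyl, so only the 2,3-alkene reacts and the distal alkene is left alone. D-(−)-Tartrate should give the (2R,3S) oxirane, whose CH carbon becomes C4 and whose quaternary carbon becomes C3; the (Z) geometry of 1 is stored as the cis-oxirane.

Step 2
Reactants: 2 [(2R,3S)-3-methyl-3-(4-methylpent-3-en-1-yl)oxiran-2-yl]methanol
Product: 3 [(2R,3S)-3-methyl-3-(4-methylpent-3-en-1-yl)oxiran-2-yl]methyl trifluoromethanesulfonate
Conditions: Tf2O, 2,6-lutidine, CH2Cl2, −78 °C; cold aqueous work-up, used at once without purification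
Reagents that add atoms: trifluoromethanesulfonic anhydride, O=S(=O)(OS(=O)(=O)C(F)(F)F)C(F)(F)F
Why: O-Sulfonylation of a primary alcohol with a hindered base; no stereocentre is touched. The triflate is chosen because it can be displaced at −78 °C, well below the temperature at which a trisubstituted oxirane is opened by a carbanion.

Step 3
Reactants: 3 [(2R,3S)-3-methyl-3-(4-methylpent-3-en-1-yl)oxiran-2-yl]methyl trifluoromethanesulfonate; 4 1-(trimethylsilyl)propyne
Product: 6 trimethyl{4-[(2R,3S)-3-methyl-3-(4-methylpent-3-en-1-yl)oxiran-2-yl]but-1-yn-1-yl}silane, via lithiated silylpropyne 5 (not isolated)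
Conditions: 4, n-BuLi, THF, −78 to −20 °C; then 3, THF, −78 °C
Reagents that add atoms: none
Why: SN2 alkylation of a propargylic organolithium at a primary triflate; the silyl cap directs reaction to the CH2 terminus and blocks the acetylenic position. The C5–C6 bond forms and the oxirane stereocentres are not involved.

Step 4
Reactants: 6 trimethyl{4-[(2R,3S)-3-methyl-3-(4-methylpent-3-en-1-yl)oxiran-2-yl]but-1-yn-1-yl}silane
Product: 7 4-[(2R,3S)-3-methyl-3-(4-methylpent-3-en-1-yl)oxiran-2-yl]but-1-yne
Conditions: K2CO3, MeOH, rt
Reagents that add atoms: none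
Why: Methoxide-induced protodesilylation of an alkynylsilane; the trisubstituted oxirane is inert to carbonate in methanol at room temperature.

Step 5
Reactants: 7 4-[(2R,3S)-3-methyl-3-(4-methylpent-3-en-1-yl)oxiran-2-yl]but-1-yne
Product: 9 ethyl 5-[(2R,3S)-3-methyl-3-(4-methylpent-3-en-1-yl)oxiran-2-yl]pent-2-ynoate, via lithium acetylide 8 (not isolated)
Conditions: n-BuLi, THF, −78 °C; then ClCO2Et, −78 to −40 °C
Reagents that add atoms: ethyl chloroformate, CCOC(=O)Cl
Why: C-Acylation of a lithium acetylide with a chloroformate, which installs the future C1' and activates the alkyne for conjugate addition. Without a Lewis acid the oxirane does not react with the acetylide at −78 °C, and intramolecular attack would need an impossible small cycloalkyne.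

Step 6
Reactants: 9 ethyl 5-[(2R,3S)-3-methyl-3-(4-methylpent-3-en-1-yl)oxiran-2-yl]pent-2-ynoate
Product: 10 ethyl (2Z)-3-methyl-5-[(2R,3S)-3-methyl-3-(4-methylpent-3-en-1-yl)oxiran-2-yl]pent-2-enoate
Conditions: Me2CuLi (from CuI and MeLi), THF, −78 °C; MeOH, then aq. NH4Cl at −78 °C
Reagents that add atoms: lithium dimethylcuprate, [Li+].C[Cu-]C
Why: syn-Carbocupration (conjugate addition) of a Gilman cuprate to an alkynoate: methyl and copper add to the same side, and protonation at −78 °C with retention puts the chain cis to the ester, giving the (Z)-enoate. Quenching cold prevents equilibration through the allenolate, and a trisubstituted oxirane is not opened by the cuprate at this temperature.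

Step 7
Reactants: 10 ethyl (2Z)-3-methyl-5-[(2R,3S)-3-methyl-3-(4-methylpent-3-en-1-yl)oxiran-2-yl]pent-2-enoate
Product: 11 (2Z)-3-methyl-5-[(2R,3S)-3-methyl-3-(4-methylpent-3-en-1-yl)oxiran-2-yl]pent-2-en-1-ol
Conditions: i-Bu2AlH, CH2Cl2, −78 °C; aq. KNaC4H4O6
Reagents that add atoms: none
Why: 1,2-Reduction of an enoate to the allylic alcohol with retention of alkene geometry; at −78 °C the aluminium hydride does not open a trisubstituted oxirane.

Step 8
Reactants: 11 (2Z)-3-methyl-5-[(2R,3S)-3-methyl-3-(4-methylpent-3-en-1-yl)oxiran-2-yl]pent-2-en-1-ol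
Product: 12 (2Z)-3-methyl-5-[(2R,3S)-3-methyl-3-(4-methylpent-3-en-1-yl)oxiran-2-yl]pent-2-en-1-yl acetate
Conditions: Ac2O, Et3N, 4-(dimethylamino)pyridine (cat.), CH2Cl2, 0 °C
Reagents that add atoms: acetic anhydride, CC(=O)OC(C)=O
Why: Acylation of a primary alcohol; the acetate keeps the oxygen from trapping the cation or binding the Lewis acid irreversibly in the next step.

Step 9
Reactants: 12 (2Z)-3-methyl-5-[(2R,3S)-3-methyl-3-(4-methylpent-3-en-1-yl)oxiran-2-yl]pent-2-en-1-yl acetate
Product: 14 [(1S,2R,3S,4R)-1,3-dimethyl-3-(4-methylpent-3-en-1-yl)-7-oxabicyclo[2.2.1]heptan-2-yl]methyl acetate (CH2OAc endo, homoprenyl exo), via tertiary cyclohexyl cation 13 (not isolated)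
Conditions: MeAlCl2 (hexanes, 2 equiv), CH2Cl2, −78 °C; aq. NaHCO3
Reagents that add atoms: none
Why: Lewis-acid-triggered epoxide–alkene cationic cyclisation ended by ether formation, a path known for epoxygeranyl-type esters: MeAlCl2 ionises the oxirane at its quaternary carbon, the (Z)-alkene attacks anti through the future C2 (inversion at C3) in a chair-like array, and the aluminium-bound oxygen on C4 then captures cation 13 across the ring to form O7–C1. The cis-oxirane should place the homoprenyl group syn to oxygen (exo) and the (Z)-alkene the acetoxymethyl group anti to it (endo), so C1, C2 and C3 follow from C4 and the two geometries. MeAlCl2 also removes stray protons as methane, and the distal alkene cannot reach either cationic centre through a five- or six-membered ring with Markovnikov polarity.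

Step 10
Reactants: 14 [(1S,2R,3S,4R)-1,3-dimethyl-3-(4-methylpent-3-en-1-yl)-7-oxabicyclo[2.2.1]heptan-2-yl]methyl acetate
Product: 15 [(1S,2R,3S,4R)-1,3-dimethyl-3-(4-methylpent-3-en-1-yl)-7-oxabicyclo[2.2.1]heptan-2-yl]methanol
Conditions: K2CO3, MeOH, rt
Reagents that add atoms: none
Why: Base-catalysed transesterification of a primary acetate; nothing else in the molecule responds to methoxide.

Step 11
Reactants: 15 [(1S,2R,3S,4R)-1,3-dimethyl-3-(4-methylpent-3-en-1-yl)-7-oxabicyclo[2.2.1]heptan-2-yl]methanol
Product: 16 (1S,2S,3S,4R)-1,3-dimethyl-3-(4-methylpent-3-en-1-yl)-7-oxabicyclo[2.2.1]heptane-2-carbaldehyde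
Conditions: Dess–Martin periodinane, NaHCO3, CH2Cl2, 0 °C to rt
Reagents that add atoms: none
Why: Dess–Martin oxidation under buffered, near-neutral conditions, chosen so that C2, now α to a formyl group, is not epimerised; the alkene and the ether are inert.

Step 12
Reactants: 16 (1S,2S,3S,4R)-1,3-dimethyl-3-(4-methylpent-3-en-1-yl)-7-oxabicyclo[2.2.1]heptane-2-carbaldehyde
Product: 17 (1S,2S,3S,4R)-2-ethenyl-1,3-dimethyl-3-(4-methylpent-3-en-1-yl)-7-oxabicyclo[2.2.1]heptane
Conditions: Ph3PCH3Br, KN(SiMe3)2, THF, 0 °C; then 16, −78 to 0 °C
Reagents that add atoms: methyltriphenylphosphonium bromide (as its ylide), C[P+](c1ccccc1)(c1ccccc1)c1ccccc1.[Br-]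
Why: Wittig methylenation; the small unstabilised ylide adds to the hindered aldehyde at low temperature, faster than deprotonation at the shielded C2. The C1'=C2' bond forms.

Step 13
Reactants: 18 but-2-yn-1-ol
Product: 20 (2Z)-3-iodobut-2-en-1-ol, via cyclic alkenylaluminate 19 (not isolated)
Conditions: NaAlH2(OCH2CH2OMe)2, THF, 0 °C to rt; then I2, THF, −78 °C
Reagents that add atoms: iodine, II
Why: Alkoxide-directed trans-hydroalumination of a propargylic alcohol puts hydride on C2 and aluminium on C3 within the five-membered ring of 19; iodinolysis with retention gives the (Z)-iodide, with iodine cis to the hydroxymethyl group.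

Step 14
Reactants: 17 (1S,2S,3S,4R)-2-ethenyl-1,3-dimethyl-3-(4-methylpent-3-en-1-yl)-7-oxabicyclo[2.2.1]heptane; 20 (2Z)-3-iodobut-2-en-1-ol
Product: 22 (2Z)-5-[(1S,2S,3S,4R)-1,3-dimethyl-3-(4-methylpent-3-en-1-yl)-7-oxabicyclo[2.2.1]heptan-2-yl]-3-methylpent-2-en-1-ol, via B-alkyl-9-borabicyclononane 21 (not isolated)
Conditions: 9-BBN, THF, 0 °C to rt; then 20, Pd(dppf)Cl2 (5 mol %), AsPh3, aq. Cs2CO3, DMF, rt
Reagents that add atoms: none
Why: Anti-Markovnikov hydroboration with 9-BBN is selective for the monosubstituted alkene over the trisubstituted one, and the B-alkyl Suzuki–Miyaura coupling (zerovalent palladium formed in the flask) joins C2' to C3' with retention of the iodide geometry. The (Z) trisubstituted allylic alcohol is thus obtained as a single geometric isomer without a protecting group.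

Step 15
Reactants: 22 (2Z)-5-[(1S,2S,3S,4R)-1,3-dimethyl-3-(4-methylpent-3-en-1-yl)-7-oxabicyclo[2.2.1]heptan-2-yl]-3-methylpent-2-en-1-ol
Product: 23 [(2R,3S)-3-{2-[(1S,2S,3S,4R)-1,3-dimethyl-3-(4-methylpent-3-en-1-yl)-7-oxabicyclo[2.2.1]heptan-2-yl]ethyl}-3-methyloxiran-2-yl]methanol
Conditions: Ti(OiPr)4 (cat.), D-(−)-diethyl tartrate, t-BuOOH, 4 Å molecular sieves, CH2Cl2, −20 °C
Reagents that add atoms: tert-butyl hydroperoxide, CC(C)(C)OO
Why: Sharpless asymmetric epoxidation of a (Z)-trisubstituted allylic alcohol, the same substrate type as in step 1, so D-(−)-tartrate should again give the (2R,3S) oxirane; its quaternary carbon is the future C3'(S). The ring stereocentres are too far away to influence the result and the homoprenyl alkene has no directing hydroxyl.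

Step 16
Reactants: 23 [(2R,3S)-3-{2-[(1S,2S,3S,4R)-1,3-dimethyl-3-(4-methylpent-3-en-1-yl)-7-oxabicyclo[2.2.1]heptan-2-yl]ethyl}-3-methyloxiran-2-yl]methanol
Product: 24 (2S,3S)-2-(iodomethyl)-3-methyl-3-{2-[(1S,2S,3S,4R)-1,3-dimethyl-3-(4-methylpent-3-en-1-yl)-7-oxabicyclo[2.2.1]heptan-2-yl]ethyl}oxirane
Conditions: I2, PPh3, imidazole, CH2Cl2, 0 °C, dark
Reagents that add atoms: iodine, II
Why: Appel-type iodination of a primary alcohol under neutral conditions that leave the oxirane closed; the change of descriptor at the CH carbon is formal only.

Step 17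
Reactants: 24 (2S,3S)-2-(iodomethyl)-3-methyl-3-{2-[(1S,2S,3S,4R)-1,3-dimethyl-3-(4-methylpent-3-en-1-yl)-7-oxabicyclo[2.2.1]heptan-2-yl]ethyl}oxirane
Product: 25 (3S)-5-[(1S,2S,3S,4R)-1,3-dimethyl-3-(4-methylpent-3-en-1-yl)-7-oxabicyclo[2.2.1]heptan-2-yl]-3-methylpent-1-en-3-ol
Conditions: Zn dust, AcOH, EtOH, rt
Reagents that add atoms: none
Why: Reductive β-elimination: zinc inserts into the C–I bond and the oxirane opens to the vinyl carbinol. The C3'–O bond is never broken, so the configuration set in step 15 is carried over as C3'(S).

Step 18
Reactants: 25 (3S)-5-[(1S,2S,3S,4R)-1,3-dimethyl-3-(4-methylpent-3-en-1-yl)-7-oxabicyclo[2.2.1]heptan-2-yl]-3-methylpent-1-en-3-ol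
Product: 27 (3S)-5-[(1S,2S,3S,4R)-3-[(3S)-3-bromo-4-chloro-4-methylpentyl]-1,3-dimethyl-7-oxabicyclo[2.2.1]heptan-2-yl]-3-methylpent-1-en-3-ol (CNP0297543.1), via bromonium ion 26 (not isolated)
Conditions: vanadium-dependent bromoperoxidase (recombinant, algal; cofactor Na3VO4), KBr (1.2 equiv), KCl (3 M), H2O2 (1.1 equiv, slow addition), MES buffer pH 6.0 / t-BuOH (2:1), 25 °C
Reagents that add atoms: potassium bromide, [K+].[Br-]; potassium chloride, [K+].[Cl-]
Why: Proposed new method: the vanadate cofactor (pentavalent vanadium, no redox change at the metal) binds H2O2 as a peroxide and oxidises bromide to an enzyme-held hypobromite equivalent, which should transfer Br+ to the C3''=C4'' alkene of 25 to give bromonium ion 26; chloride, present in large excess, then opens 26 at tertiary C4'' from the side opposite bromine, so the C3''–Br and C4''–Cl bonds form anti and Markovnikov. The closest known reaction type is bromonium transfer by vanadium bromoperoxidases to terpene alkenes, which ends in bromohydrins or bromo-cyclised products, together with titanium-catalysed enantioselective bromochlorination of allylic alcohols for the halide pairing; capture of an enzyme-generated bromonium ion by external chloride has not been shown. No ring is closed: the C3' hydroxyl would need a ring of nine or more atoms and O7 is a hindered dialkyl ether, so neither can compete with halide. The one new stereocentre, C3''(S), must be set by the enzyme pocket presenting one alkene face to the bound hypobromite, because the nearest substrate stereocentre, C3, is three bonds away and exerts no bias. Chemoselectivity for the trisubstituted alkene over the C4'=C5' vinyl group follows from its higher nucleophilicity, as expected from nerolidol-type substrates that carry the same vinyl carbinol, and regioselectivity follows from the larger positive charge at the tertiary carbon of 26. Chloride-over-water selectivity rests only on the chloride concentration and the tert-butanol co-solvent, and H2O2 is added slowly so that free HOBr, which would brominate without facial control, does not build up. Any C3'' epimer or bromohydrin would be removed by chromatography.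

## Compound list

1 | nerol, (2Z)-3,7-dimethylocta-2,6-dien-1-ol | CC(C)=CCC/C(C)=C\CO | starting material
2 | [(2R,3S)-3-methyl-3-(4-methylpent-3-en-1-yl)oxiran-2-yl]methanol | OC[C@H]1O[C@@]1(C)CCC=C(C)C | intermediate
3 | [(2R,3S)-3-methyl-3-(4-methylpent-3-en-1-yl)oxiran-2-yl]methyl trifluoromethanesulfonate | FC(F)(F)S(=O)(=O)OC[C@H]1O[C@@]1(C)CCC=C(C)C | intermediate
4 | 1-(trimethylsilyl)propyne | CC#C[Si](C)(C)C | starting material
5 | [3-(trimethylsilyl)prop-2-yn-1-yl]lithium | [Li]CC#C[Si](C)(C)C | intermediate
6 | trimethyl{4-[(2R,3S)-3-methyl-3-(4-methylpent-3-en-1-yl)oxiran-2-yl]but-1-yn-1-yl}silane | C[Si](C)(C)C#CCC[C@H]1O[C@@]1(C)CCC=C(C)C | intermediate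
7 | 4-[(2R,3S)-3-methyl-3-(4-methylpent-3-en-1-yl)oxiran-2-yl]but-1-yne | C#CCC[C@H]1O[C@@]1(C)CCC=C(C)C | intermediate
8 | lithium acetylide of 7, {4-[(2R,3S)-3-methyl-3-(4-methylpent-3-en-1-yl)oxiran-2-yl]but-1-yn-1-yl}lithium | [Li]C#CCC[C@H]1O[C@@]1(C)CCC=C(C)C | intermediate
9 | ethyl 5-[(2R,3S)-3-methyl-3-(4-methylpent-3-en-1-yl)oxiran-2-yl]pent-2-ynoate | CCOC(=O)C#CCC[C@H]1O[C@@]1(C)CCC=C(C)C | intermediate
10 | ethyl (2Z)-3-methyl-5-[(2R,3S)-3-methyl-3-(4-methylpent-3-en-1-yl)oxiran-2-yl]pent-2-enoate | CCOC(=O)/C=C(C)\CC[C@H]1O[C@@]1(C)CCC=C(C)C | intermediate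
11 | (2Z)-3-methyl-5-[(2R,3S)-3-methyl-3-(4-methylpent-3-en-1-yl)oxiran-2-yl]pent-2-en-1-ol | OC/C=C(C)\CC[C@H]1O[C@@]1(C)CCC=C(C)C | intermediate
12 | (2Z)-3-methyl-5-[(2R,3S)-3-methyl-3-(4-methylpent-3-en-1-yl)oxiran-2-yl]pent-2-en-1-yl acetate | CC(=O)OC/C=C(C)\CC[C@H]1O[C@@]1(C)CCC=C(C)C | intermediate
13 | tertiary cyclohexyl cation: 2-(acetoxymethyl)-1-methylcyclohexyl cation carrying 3-methyl, 3-(4-methylpent-3-en-1-yl) and a 4-oxy dichloro(methyl)aluminate group | CC(=O)OC[C@H]1[C@](C)(CCC=C(C)C)[C@H](O[Al-](C)(Cl)Cl)CC[C+]1C | intermediate
14 | [(1S,2R,3S,4R)-1,3-dimethyl-3-(4-methylpent-3-en-1-yl)-7-oxabicyclo[2.2.1]heptan-2-yl]methyl acetate | CC(=O)OC[C@H]1[C@](C)(CCC=C(C)C)[C@H]2CC[C@]1(C)O2 | intermediate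
15 | [(1S,2R,3S,4R)-1,3-dimethyl-3-(4-methylpent-3-en-1-yl)-7-oxabicyclo[2.2.1]heptan-2-yl]methanol | OC[C@H]1[C@](C)(CCC=C(C)C)[C@H]2CC[C@]1(C)O2 | intermediate
16 | (1S,2S,3S,4R)-1,3-dimethyl-3-(4-methylpent-3-en-1-yl)-7-oxabicyclo[2.2.1]heptane-2-carbaldehyde | O=C[C@H]1[C@](C)(CCC=C(C)C)[C@H]2CC[C@]1(C)O2 | intermediate
17 | (1S,2S,3S,4R)-2-ethenyl-1,3-dimethyl-3-(4-methylpent-3-en-1-yl)-7-oxabicyclo[2.2.1]heptane | C=C[C@H]1[C@](C)(CCC=C(C)C)[C@H]2CC[C@]1(C)O2 | intermediate
18 | but-2-yn-1-ol | CC#CCO | starting material
19 | cyclic (Z)-alkenylaluminate: sodium 2,2-bis(2-methoxyethoxy)-3-methyl-2,5-dihydro-1,2-oxaluminol-2-uide | CC1=CCO[Al-]1(OCCOC)OCCOC.[Na+] | intermediate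
20 | (2Z)-3-iodobut-2-en-1-ol | C/C(I)=C/CO | intermediate
21 | 9-{2-[(1S,2S,3S,4R)-1,3-dimethyl-3-(4-methylpent-3-en-1-yl)-7-oxabicyclo[2.2.1]heptan-2-yl]ethyl}-9-borabicyclo[3.3.1]nonane | C1CC2CCCC(C1)B2CC[C@H]1[C@](C)(CCC=C(C)C)[C@H]2CC[C@]1(C)O2 | intermediate
22 | (2Z)-5-[(1S,2S,3S,4R)-1,3-dimethyl-3-(4-methylpent-3-en-1-yl)-7-oxabicyclo[2.2.1]heptan-2-yl]-3-methylpent-2-en-1-ol | OC/C=C(C)\CC[C@H]1[C@](C)(CCC=C(C)C)[C@H]2CC[C@]1(C)O2 | intermediate
23 | [(2R,3S)-3-{2-[(1S,2S,3S,4R)-1,3-dimethyl-3-(4-methylpent-3-en-1-yl)-7-oxabicyclo[2.2.1]heptan-2-yl]ethyl}-3-methyloxiran-2-yl]methanol | OC[C@H]1O[C@@]1(C)CC[C@H]2[C@](C)(CCC=C(C)C)[C@H]3CC[C@]2(C)O3 | intermediate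
24 | (2S,3S)-2-(iodomethyl)-3-methyl-3-{2-[(1S,2S,3S,4R)-1,3-dimethyl-3-(4-methylpent-3-en-1-yl)-7-oxabicyclo[2.2.1]heptan-2-yl]ethyl}oxirane | IC[C@H]1O[C@@]1(C)CC[C@H]2[C@](C)(CCC=C(C)C)[C@H]3CC[C@]2(C)O3 | intermediate
25 | (3S)-5-[(1S,2S,3S,4R)-1,3-dimethyl-3-(4-methylpent-3-en-1-yl)-7-oxabicyclo[2.2.1]heptan-2-yl]-3-methylpent-1-en-3-ol | C=C[C@@](C)(O)CC[C@H]1[C@](C)(CCC=C(C)C)[C@H]2CC[C@]1(C)O2 | intermediate
26 | bromonium ion of 25 bridging C3'' and C4'', with C3'' configured as in 27 | C=C[C@@](C)(O)CC[C@H]1[C@](C)(CC[C@H]([Br+]3)C3(C)C)[C@H]2CC[C@]1(C)O2 | intermediate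
27 | (3S)-5-[(1S,2S,3S,4R)-3-[(3S)-3-bromo-4-chloro-4-methylpentyl]-1,3-dimethyl-7-oxabicyclo[2.2.1]heptan-2-yl]-3-methylpent-1-en-3-ol (CNP0297543.1) | C=C[C@@](C)(O)CC[C@H]1[C@](C)(CC[C@H](Br)C(C)(C)Cl)[C@H]2CC[C@]1(C)O2 | target

## Step count and least certain steps

Total: 18 steps. Longest linear sequence: 17 steps (1 to 27 through steps 1–12 and 14–18); step 13 is a one-step side branch.

**Step 18 (key step).** The most likely failures are poor facial selectivity at C3'', if the oxidised bromine leaves the enzyme as free HOBr before reaching the alkene, and capture of 26 by water to give a bromohydrin, since water is the bulk nucleophile. Loss of enzyme activity in the co-solvent needed to dissolve a C20 terpenoid is a further risk. Fallback with known chemistry, setting out from 25: treatment with tetrabutylammonium dichlorobromate (Bu4N+ BrCl2−) in CH2Cl2 at −78 °C. This is a stoichiometric BrCl source that adds anti and Markovnikov to trisubstituted alkenes faster than to a vinyl group, but without facial bias. It should give 27 together with its C3'' epimer, the (3''R)-bromochloride F1, and the route is rejoined at 27 after preparative HPLC. Control is replaced by separation, at the cost of about half the material.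

**Step 9.** The cation 13 may lose a proton before the oxygen closes the bridge, because bridging requires the ring to reach a boat with the oxygen axial. The oxirane may also rearrange to a ketone by hydride shift, or the alkene may attack through a boat-like array, which would place the acetoxymethyl group exo. Fallback, setting out from 12: the cyclisation is run deliberately to the monocyclic stage with ZrCl4 in CH2Cl2 to give the cyclohexenol [(1R,5R,6S)-5-hydroxy-2,6-dimethyl-6-(4-methylpent-3-en-1-yl)cyclohex-2-en-1-yl]methyl acetate F2. PhSeCl (CH2Cl2, −78 °C) then closes the O7–C1 bond by selenoetherification, with selenium entering anti at C6, to give the 6-endo-phenylselanyl derivative of 14, F3. Bu3SnH with azobisisobutyronitrile in toluene at 80 °C removes selenium and returns the route to 14. This separates C–C from C–O bond formation so that each can be optimised alone.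

**Step 3.** The hard, basic propargyllithium 5 may attack the oxirane or deprotonate next to the triflate, and 3 may decompose before it is consumed. Fallback, setting out from 3: the softer dianion of ethyl acetoacetate (NaH, then n-BuLi, THF, 0 °C; 3 added at −78 °C) displaces the triflate through its γ-carbon to give the β-keto ester ethyl 5-[(2R,3S)-3-methyl-3-(4-methylpent-3-en-1-yl)oxiran-2-yl]-3-oxopentanoate F4. O-Phosphorylation with ClP(O)(OEt)2, Et3N and 4-(dimethylamino)pyridine in a dipolar aprotic solvent should give the (E)-enol phosphate F5, with the phosphate trans to the ester. Me2CuLi at −78 °C replaces the phosphate by methyl with retention, and the route is rejoined at 10. Compounds 6, 7 and 9 are bypassed, and the (Z) geometry then depends on the geometry of the enol phosphate.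

**Step 14.** Transmetalation from the β-branched alkylborane 21 to palladium may be slow, so that protodeboronation or β-hydride elimination takes over, and the free hydroxyl of 20 may bind boron. Fallback, setting out from 16:
- Wittig reaction with 1-(triphenylphosphoranylidene)propan-2-one (toluene, 90 °C) gives the enone (3E)-4-[(1S,2S,3S,4R)-1,3-dimethyl-3-(4-methylpent-3-en-1-yl)-7-oxabicyclo[2.2.1]heptan-2-yl]but-3-en-2-one F6.
- Conjugate reduction with [(Ph3P)CuH]6 gives the methyl ketone F7.
- Horner–Wadsworth–Emmons reaction with triethyl phosphonoacetate and NaH gives mainly the (E)-enoate F8, the (Z) isomer being removed by chromatography.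
- i-Bu2AlH gives the (E)-allylic alcohol F9.
- Sharpless epoxidation, now with L-(+)-diethyl tartrate because the alkene is (E), gives the (2S,3S)-epoxy alcohol F10.
- I2/PPh3/imidazole gives the iodide F11, and Zn/AcOH returns the route to 25 with the same C3'(S) configuration.

This exchanges the cross-coupling for carbonyl olefination, at the cost of two more steps and a geometric separation.

## Further compounds

F1 | step 18 | (3S)-5-[(1S,2S,3S,4R)-3-[(3R)-3-bromo-4-chloro-4-methylpentyl]-1,3-dimethyl-7-oxabicyclo[2.2.1]heptan-2-yl]-3-methylpent-1-en-3-ol (C3'' epimer of 27) | C=C[C@@](C)(O)CC[C@H]1[C@](C)(CC[C@@H](Br)C(C)(C)Cl)[C@H]2CC[C@]1(C)O2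
F2 | step 9 | [(1R,5R,6S)-5-hydroxy-2,6-dimethyl-6-(4-methylpent-3-en-1-yl)cyclohex-2-en-1-yl]methyl acetate | CC(=O)OC[C@H]1[C@](C)(CCC=C(C)C)[C@H](O)CC=C1C
F3 | step 9 | 6-endo-phenylselanyl derivative of 14, [1,3-dimethyl-3-(4-methylpent-3-en-1-yl)-6-(phenylselanyl)-7-oxabicyclo[2.2.1]heptan-2-yl]methyl acetate | CC(=O)OC[C@H]1[C@](C)(CCC=C(C)C)[C@H]2C[C@@H]([Se]c3ccccc3)[C@]1(C)O2
F4 | step 3 | ethyl 5-[(2R,3S)-3-methyl-3-(4-methylpent-3-en-1-yl)oxiran-2-yl]-3-oxopentanoate | CCOC(=O)CC(=O)CC[C@H]1O[C@@]1(C)CCC=C(C)C
F5 | step 3 | ethyl (2E)-3-[(diethoxyphosphoryl)oxy]-5-[(2R,3S)-3-methyl-3-(4-methylpent-3-en-1-yl)oxiran-2-yl]pent-2-enoate | CCOC(=O)/C=C(OP(=O)(OCC)OCC)\CC[C@H]1O[C@@]1(C)CCC=C(C)C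
F6 | step 14 | (3E)-4-[(1S,2S,3S,4R)-1,3-dimethyl-3-(4-methylpent-3-en-1-yl)-7-oxabicyclo[2.2.1]heptan-2-yl]but-3-en-2-one | CC(=O)/C=C/[C@H]1[C@](C)(CCC=C(C)C)[C@H]2CC[C@]1(C)O2
F7 | step 14 | 4-[(1S,2S,3S,4R)-1,3-dimethyl-3-(4-methylpent-3-en-1-yl)-7-oxabicyclo[2.2.1]heptan-2-yl]butan-2-one | CC(=O)CC[C@H]1[C@](C)(CCC=C(C)C)[C@H]2CC[C@]1(C)O2
F8 | step 14 | ethyl (2E)-5-[(1S,2S,3S,4R)-1,3-dimethyl-3-(4-methylpent-3-en-1-yl)-7-oxabicyclo[2.2.1]heptan-2-yl]-3-methylpent-2-enoate | CCOC(=O)/C=C(C)/CC[C@H]1[C@](C)(CCC=C(C)C)[C@H]2CC[C@]1(C)O2
F9 | step 14 | (2E)-5-[(1S,2S,3S,4R)-1,3-dimethyl-3-(4-methylpent-3-en-1-yl)-7-oxabicyclo[2.2.1]heptan-2-yl]-3-methylpent-2-en-1-ol | OC/C=C(C)/CC[C@H]1[C@](C)(CCC=C(C)C)[C@H]2CC[C@]1(C)O2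
F10 | step 14 | [(2S,3S)-3-{2-[(1S,2S,3S,4R)-1,3-dimethyl-3-(4-methylpent-3-en-1-yl)-7-oxabicyclo[2.2.1]heptan-2-yl]ethyl}-3-methyloxiran-2-yl]methanol | OC[C@@H]1O[C@@]1(C)CC[C@H]2[C@](C)(CCC=C(C)C)[C@H]3CC[C@]2(C)O3
F11 | step 14 | (2R,3S)-2-(iodomethyl)-3-methyl-3-{2-[(1S,2S,3S,4R)-1,3-dimethyl-3-(4-methylpent-3-en-1-yl)-7-oxabicyclo[2.2.1]heptan-2-yl]ethyl}oxirane | IC[C@@H]1O[C@@]1(C)CC[C@H]2[C@](C)(CCC=C(C)C)[C@H]3CC[C@]2(C)O3
A1 | alternative 1 | (S)-linalool, (3S)-3,7-dimethylocta-1,6-dien-3-ol | C=C[C@@](C)(O)CCC=C(C)C
A2 | alternative 1 | 2-diazo-1-[(2S)-2-methyloxolan-2-yl]ethan-1-one | [N-]=[N+]=CC(=O)[C@]1(C)CCCO1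
A3 | alternative 1 | (1S,4R)-1-methyl-7-oxabicyclo[2.2.1]heptan-2-one | O=C1C[C@H]2CC[C@]1(C)O2
A4 | alternative 2 | [(1S,2R,3S,4R)-1,3-dimethyl-3-(4-methylpent-3-en-1-yl)-7-oxabicyclo[2.2.1]heptan-2-yl]methyl acetate (identical with 14) | CC(=O)OC[C@H]1[C@](C)(CCC=C(C)C)[C@H]2CC[C@]1(C)O2
A5 | alternative 3 | (4S)-2,4-dimethyl-4-[(triethylsilyl)oxy]cyclohex-2-en-1-one | CC1=C[C@@](C)(O[Si](CC)(CC)CC)CCC1=O
A6 | alternative 3 | [2-(2-methyl-1,3-dioxolan-2-yl)ethyl]magnesium bromide | CC1(CC[Mg]Br)OCCO1
A7 | alternative 3 | 2-allyl-2,4-dimethyl-3-[2-(2-methyl-1,3-dioxolan-2-yl)ethyl]-4-[(triethylsilyl)oxy]cyclohexan-1-one, allyl trans to the C3 chain and the chain trans to the silyloxy group | CC1(CC[C@H]2[C@](C)(CC=C)C(=O)CC[C@]2(C)O[Si](CC)(CC)CC)OCCO1
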